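**Retrosynthetic overview**
1. The target is a trans-1,4-disubstituted tetralin: aromatic ring A (C4a, C5–C8, C8a; C5–H, C6–CO2H, C7–OH, C8–OH) fused to saturated ring B (C1 methyl, C4 side chain C1′–C7′).
2. Key disconnection: both aryl–alkyl bonds of ring B (C4a–C4 and C8a–C1) are made by an intramolecular aryne–diene [4+2] between the aryne C4a≡C8a of ring A and the (3E,1Z)-diene C4=C3–C2=C1–CH3; C2=C3 is then saturated.
3. Enabling feature: C5 is the only unsubstituted carbon of ring A and lies peri to C4, and the C1′ hydroxyl oxygen is three bonds from C4. A temporary C5–SiMe2–O–C1′ tether (seven-membered ring C4a–C5–Si–O–C1′–C2′–C4) therefore fixes the regiochemistry, relays C2′ to C4 and C1, and is erased by fluoride as C5–H and C1′–OH, both present in the target.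
4. Ring order: ring A is bought (methyl 2,3-dihydroxybenzoate; catechol masked as acetonide, then brominated and silylated); ring B and the temporary oxasilepine ring close together in the key step; the temporary ring is opened afterwards.
5. Stereochemistry: C6′ is bought, C2′ is set by Evans hydroxymethylation, and C4 and C1 are relayed from C2′ in the key step (trans from the E-linked C2′ and the Z-methyl of the diene).

Key step: step 16

Remark: tetralin numbering is used throughout (C1 = CH–CH3, C4 = CH bearing the side chain, C6 = carboxyl-bearing carbon; side chain C1′ = CH2OH on C2′, C2′ attached to C4, C6′ = CH–CH3, C7′ = second CH2OH); the three starting materials 1, 5 and 16 are assumed to be purchased.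

**Side-chain/diene fragment**

Step 1
Reactants: 1 (R)-3-bromo-2-methylpropan-1-ol
Product: 2 (R)-(3-bromo-2-methylpropoxy)(tert-butyl)diphenylsilane
Conditions: TBDPSCl, imidazole, DMF, 0 °C to rt
Reagents that add atoms: tert-butylchlorodiphenylsilane, CC(C)(C)[Si](Cl)(c1ccccc1)c1ccccc1
Why: Standard silylation of a primary alcohol; the purchased stereocentre (future C6′) is not involved.

Step 2
Reactants: 2 (R)-(3-bromo-2-methylpropoxy)(tert-butyl)diphenylsilane
Product: 3 (S)-tert-butyl[(2-methyloct-7-en-1-yl)oxy]diphenylsilane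
Conditions: pent-4-enylmagnesium bromide, Li2CuCl4 (5 mol %), NMP, THF, 0 °C
Reagents that add atoms: pent-4-enylmagnesium bromide, C=CCCC[Mg]Br
Why: Copper-catalysed Kumada-type (Kochi) sp3–sp3 coupling of a primary bromide with a primary Grignard reagent; the β-stereocentre is untouched.

Step 3
Reactants: 3 (S)-tert-butyl[(2-methyloct-7-en-1-yl)oxy]diphenylsilane
Product: 4 (S)-7-(tert-butyldiphenylsilyloxy)-6-methylheptanoic acid
Conditions: RuCl3·xH2O (2 mol %), NaIO4, CCl4/MeCN/H2O, rt, short reaction time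
Reagents that add atoms: sodium periodate, [Na+].[O-]I(=O)(=O)=O; water, O
Why: RuO4-catalysed oxidative cleavage of a terminal alkene to the carboxylic acid, a transformation that should tolerate the silyl ether.

Step 4
Reactants: 4 (S)-7-(tert-butyldiphenylsilyloxy)-6-methylheptanoic acid; 5 (S)-4-benzyl-1,3-oxazolidin-2-one
Product: 7 (S)-4-benzyl-3-[(S)-7-(tert-butyldiphenylsilyloxy)-6-methylheptanoyl]-1,3-oxazolidin-2-one, via mixed pivalic anhydride 6 (not isolated)
Conditions: PivCl, Et3N, THF, −20 °C; then 5, LiCl, rt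
Reagents that add atoms: none
Why: N-Acylation of the oxazolidinone through the mixed anhydride, the standard entry to Evans imides.

Step 5
Reactants: 7 (S)-4-benzyl-3-[(S)-7-(tert-butyldiphenylsilyloxy)-6-methylheptanoyl]-1,3-oxazolidin-2-one
Product: 9 (S)-4-benzyl-3-[(2R,6S)-7-(tert-butyldiphenylsilyloxy)-2-(hydroxymethyl)-6-methylheptanoyl]-1,3-oxazolidin-2-one, via titanium enolate 8 (not isolated)
Conditions: TiCl4, i-Pr2NEt, CH2Cl2, 0 °C; then 1,3,5-trioxane, TiCl4, 0 °C
Reagents that add atoms: 1,3,5-trioxane, C1OCOCO1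
Why: Evans hydroxymethylation: the chelated (Z)-titanium enolate should be attacked by TiCl4-activated trioxane on the face opposite the benzyl group, which sets the future C2′ stereocentre (2R in the imide).

Step 6
Reactants: 9 the hydroxymethyl imide
Product: 10 (2R,6S)-7-(tert-butyldiphenylsilyloxy)-2-(hydroxymethyl)-N-methoxy-N,6-dimethylheptanamide
Conditions: MeNH(OMe)·HCl, AlMe3, CH2Cl2, −10 °C to rt
Reagents that add atoms: N,O-dimethylhydroxylamine hydrochloride, CNOC.Cl
Why: Weinreb transamidation of a β-hydroxy imide with the aluminium amide releases the auxiliary without touching the α-stereocentre.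

Step 7
Reactants: 10 the hydroxy Weinreb amide
Product: 11 (2R,6S)-7-(tert-butyldiphenylsilyloxy)-N-methoxy-N,6-dimethyl-2-[(triethylsilyloxy)methyl]heptanamide
Conditions: TESCl, imidazole, CH2Cl2, 0 °C
Reagents that add atoms: chlorotriethylsilane, CC[Si](Cl)(CC)CC
Why: Silylation of the primary alcohol at the amide stage, so that no 1,3-diol monosilyl ether (silyl migration would scramble the C2′ centre) is ever formed.

Step 8
Reactants: 11 the TES-protected Weinreb amide
Product: 12 (2R,6S)-7-(tert-butyldiphenylsilyloxy)-6-methyl-2-[(triethylsilyloxy)methyl]heptanal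
Conditions: DIBAL-H (i-Bu2AlH), THF, −78 °C; Rochelle-salt work-up; used at once
Reagents that add atoms: none
Why: Reduction of a Weinreb amide stops at the aldehyde through the chelated tetrahedral intermediate; low temperature should protect the α-stereocentre.

Step 9
Reactants: 12 the aldehyde
Product: 13 (2E,4S,8S)-9-(tert-butyldiphenylsilyloxy)-8-methyl-4-[(triethylsilyloxy)methyl]non-2-enal
Conditions: Ph3P=CHCHO, toluene, 75 °C
Reagents that add atoms: (triphenylphosphoranylidene)acetaldehyde, O=CC=P(c1ccccc1)(c1ccccc1)c1ccccc1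
Why: Wittig reaction of a stabilised ylide, expected to give the (E)-enal (future C4=C3).

Step 10
Reactants: 13 the (E)-enal
Product: 14 tert-butyl{[(2S,6S,7E,9Z)-2-methyl-6-[(triethylsilyloxy)methyl]undeca-7,9-dien-1-yl]oxy}diphenylsilane
Conditions: EtPPh3Br, KHMDS (KN(SiMe3)2), THF, −78 to 0 °C
Reagents that add atoms: ethyltriphenylphosphonium bromide, CC[P+](c1ccccc1)(c1ccccc1)c1ccccc1.[Br-]
Why: Wittig reaction of a non-stabilised ylide under lithium-free conditions, expected to give the (Z)-alkene (future C2=C1) and so the (E,Z)-diene.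

Step 11
Reactants: 14 the TES-protected diene
Product: 15 (2S,3E,5Z)-2-[(4S)-5-(tert-butyldiphenylsilyloxy)-4-methylpentyl]hepta-3,5-dien-1-ol
Conditions: PPTS (cat.), MeOH/CH2Cl2, 0 °C
Reagents that add atoms: none
Why: Mild acid-catalysed methanolysis should remove the primary TES ether selectively beside the TBDPS ether and the diene.

**Arene fragment**

Step 12
Reactants: 16 methyl 2,3-dihydroxybenzoate
Product: 17 methyl 2,2-dimethyl-1,3-benzodioxole-4-carboxylate
Conditions: 2,2-dimethoxypropane, TsOH (cat.), toluene, reflux with removal of MeOH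
Reagents that add atoms: 2,2-dimethoxypropane, COC(C)(C)OC
Why: Acid-catalysed transketalisation masks the catechol as its isopropylidene ketal, stable to bases and fluoride.

Step 13
Reactants: 17 the acetonide ester
Product: 18 methyl 6-bromo-2,2-dimethyl-1,3-benzodioxole-4-carboxylate
Conditions: NBS, DMF, rt
Reagents that add atoms: N-bromosuccinimide, O=C1CCC(=O)N1Br
Why: Electrophilic aromatic bromination is expected para to the ring oxygen next to the ester and meta to the ester, which is the future C4a.

Step 14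
Reactants: 18 the bromo ester
Product: 20 methyl 6-bromo-5-(dimethylsilyl)-2,2-dimethyl-1,3-benzodioxole-4-carboxylate, via arylmagnesium chloride 19 (not isolated)
Conditions: TMPMgCl·LiCl, THF, −25 °C; then ClSiMe2H, −25 °C to rt
Reagents that add atoms: chlorodimethylsilane, C[SiH](C)Cl
Why: Ester-directed magnesiation by the hindered amide base at the position flanked by ester and bromine (future C5), then silylation; the ortho-bromo arylmagnesium should be stable at low temperature.

**Union, key step and endgame**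

Step 15
Reactants: 20 the aryl(dimethyl)silane; 15 the dienol
Product: 22 methyl 6-bromo-5-{dimethyl[(2S,3E,5Z)-2-[(4S)-5-(tert-butyldiphenylsilyloxy)-4-methylpentyl]hepta-3,5-dien-1-yloxy]silyl}-2,2-dimethyl-1,3-benzodioxole-4-carboxylate, via bromosilane 21 (not isolated)
Conditions: NBS (1.0 equiv), CH2Cl2, 0 °C; then 15, imidazole, DMAP (cat.), 0 °C to rt
Reagents that add atoms: none
Why: Si–H bromination followed by silyl ether formation with the primary alcohol (standard alkoxysilane synthesis) installs the C5–Si–O–C1′ tether.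

Step 16
Reactants: 22 the tethered bromoarene
Product: 25 tricyclic cycloadduct (ring B closed; C2=C3 alkene; C5–SiMe2–O–C1′ bridge intact), via aryllithium 23 (not isolated), via aryne 24 (not isolated)
Conditions: LiTMP (lithium 2,2,6,6-tetramethylpiperidide, from the amine and n-BuLi; 1.3 equiv), THF (0.005 M), −78 to −20 °C
Reagents that add atoms: none
Why: Proposed new method: LiTMP removes the only ring hydrogen (C8a–H, between the acetal oxygen and bromine), loss of LiBr gives aryne 24 (C4a≡C8a), and the tethered diene traps it in a concerted suprafacial [4+2] cycloaddition that forms C4a–C4 and C8a–C1 together; the closest known reaction types are the intramolecular aryne–diene Diels–Alder reaction of carbon-tethered acyclic dienes and the silicon-tethered intramolecular aryne–furan cycloaddition, neither shown for a silyl-ether-tethered acyclic diene with a (Z)-terminus. Ring B closes as the six-membered [4+2] ring, and the temporary seven-membered oxasilepine ring (C4a, C5, Si, O, C1′, C2′, C4) closes at the same time in a 7-exo sense (C3 stays outside it). Regioselectivity (C4 to C4a, C1 to C8a) is enforced by the tether anchored at C5 next to C4a. C1 is controlled by diene geometry: the E-linked C2′ and the Z-methyl must end up on opposite faces of ring B, so methyl and side chain are trans. C4 is controlled by C2′: in the cyclic transition state C2′–H should eclipse C3=C4 (allylic strain), C1′ leads to silicon and the C3′ chain points away from the aryne, which selects the face giving (4S) from (2′S). The step needs [4+2] to win over ene, [2+2] and amine-addition pathways, which the tether-imposed proximity, high dilution and the hindered base should secure.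

Step 17
Reactants: 25 the cycloadduct
Product: 26 tetralin siloxane (C2–C3 saturated; otherwise as 25)
Conditions: H2 (1 atm), PtO2, EtOAc, rt
Reagents that add atoms: none
Why: Catalytic hydrogenation of the isolated cis-disubstituted alkene creates no stereocentre; PtO2 is chosen to limit double-bond migration towards ring A.

Step 18
Reactants: 26 the tetralin siloxane
Product: 28 7,8-O-isopropylidene-protected target acid (C5–H; C1′–OH and C7′–OH free), via methyl ester diol 27 (not isolated)
Conditions: TBAF, THF/DMF, 60 °C; then LiOH, MeOH/H2O, 50 °C; 1 M HCl to pH 3 at 0 °C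
Reagents that add atoms: lithium hydroxide, [Li+].[OH-]
Why: Fluoride should cleave the Si–O bond and the TBDPS ether and induce ipso-protodesilylation of the arylsilane (ortho ester stabilises the aryl anion), returning C5–H and C1′–OH; saponification then frees the acid.

Step 19
Reactants: 28 the acetonide-protected acid
Product: 29 (5R,8S)-8-[(2S,6S)-1,7-dihydroxy-6-methylheptan-2-yl]-3,4-dihydroxy-5-methyl-5,6,7,8-tetrahydronaphthalene-2-carboxylic acid (target)
Conditions: 3 M HCl/THF, 50 °C, under argon
Reagents that add atoms: none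
Why: Acid hydrolysis of the isopropylidene ketal releases the catechol; no stereocentre is touched.

**Compound list**
1 | (R)-3-bromo-2-methylpropan-1-ol | C[C@H](CO)CBr | starting material
2 | (R)-(3-bromo-2-methylpropoxy)(tert-butyl)diphenylsilane | C[C@H](CO[Si](c1ccccc1)(c1ccccc1)C(C)(C)C)CBr | intermediate
3 | (S)-tert-butyl[(2-methyloct-7-en-1-yl)oxy]diphenylsilane | C[C@H](CO[Si](c1ccccc1)(c1ccccc1)C(C)(C)C)CCCCC=C | intermediate
4 | (S)-7-(tert-butyldiphenylsilyloxy)-6-methylheptanoic acid | C[C@H](CO[Si](c1ccccc1)(c1ccccc1)C(C)(C)C)CCCCC(=O)O | intermediate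
5 | (S)-4-benzyl-1,3-oxazolidin-2-one | O=C1OC[C@H](Cc2ccccc2)N1 | starting material
6 | mixed pivalic anhydride of 4 (formed in the flask) | C[C@H](CO[Si](c1ccccc1)(c1ccccc1)C(C)(C)C)CCCCC(=O)OC(=O)C(C)(C)C | intermediate
7 | (S)-4-benzyl-3-[(S)-7-(tert-butyldiphenylsilyloxy)-6-methylheptanoyl]-1,3-oxazolidin-2-one | C[C@H](CO[Si](c1ccccc1)(c1ccccc1)C(C)(C)C)CCCCC(=O)N1C(=O)OC[C@@H]1Cc1ccccc1 | intermediate
8 | trichlorotitanium (Z)-enolate of 7 (formed in the flask) | C[C@H](CO[Si](c1ccccc1)(c1ccccc1)C(C)(C)C)CCC/C=C(\O[Ti](Cl)(Cl)Cl)N1C(=O)OC[C@@H]1Cc1ccccc1 | intermediate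
9 | (S)-4-benzyl-3-[(2R,6S)-7-(tert-butyldiphenylsilyloxy)-2-(hydroxymethyl)-6-methylheptanoyl]-1,3-oxazolidin-2-one | C[C@H](CO[Si](c1ccccc1)(c1ccccc1)C(C)(C)C)CCC[C@H](CO)C(=O)N1C(=O)OC[C@@H]1Cc1ccccc1 | intermediate
10 | (2R,6S)-7-(tert-butyldiphenylsilyloxy)-2-(hydroxymethyl)-N-methoxy-N,6-dimethylheptanamide | C[C@H](CO[Si](c1ccccc1)(c1ccccc1)C(C)(C)C)CCC[C@H](CO)C(=O)N(C)OC | intermediate
11 | (2R,6S)-7-(tert-butyldiphenylsilyloxy)-N-methoxy-N,6-dimethyl-2-[(triethylsilyloxy)methyl]heptanamide | C[C@H](CO[Si](c1ccccc1)(c1ccccc1)C(C)(C)C)CCC[C@H](CO[Si](CC)(CC)CC)C(=O)N(C)OC | intermediate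
12 | (2R,6S)-7-(tert-butyldiphenylsilyloxy)-6-methyl-2-[(triethylsilyloxy)methyl]heptanal | C[C@H](CO[Si](c1ccccc1)(c1ccccc1)C(C)(C)C)CCC[C@H](CO[Si](CC)(CC)CC)C=O | intermediate
13 | (2E,4S,8S)-9-(tert-butyldiphenylsilyloxy)-8-methyl-4-[(triethylsilyloxy)methyl]non-2-enal | C[C@H](CO[Si](c1ccccc1)(c1ccccc1)C(C)(C)C)CCC[C@H](CO[Si](CC)(CC)CC)/C=C/C=O | intermediate
14 | tert-butyl{[(2S,6S,7E,9Z)-2-methyl-6-[(triethylsilyloxy)methyl]undeca-7,9-dien-1-yl]oxy}diphenylsilane | C[C@H](CO[Si](c1ccccc1)(c1ccccc1)C(C)(C)C)CCC[C@H](CO[Si](CC)(CC)CC)/C=C/C=C\C | intermediate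
15 | (2S,3E,5Z)-2-[(4S)-5-(tert-butyldiphenylsilyloxy)-4-methylpentyl]hepta-3,5-dien-1-ol | C[C@H](CO[Si](c1ccccc1)(c1ccccc1)C(C)(C)C)CCC[C@H](CO)/C=C/C=C\C | intermediate
16 | methyl 2,3-dihydroxybenzoate | COC(=O)c1cccc(O)c1O | starting material
17 | methyl 2,2-dimethyl-1,3-benzodioxole-4-carboxylate | COC(=O)c1cccc2OC(C)(C)Oc12 | intermediate
18 | methyl 6-bromo-2,2-dimethyl-1,3-benzodioxole-4-carboxylate | COC(=O)c1cc(Br)cc2OC(C)(C)Oc12 | intermediate
19 | 5-chloromagnesio derivative of 18 (formed in the flask, LiCl complex) | COC(=O)c1c([Mg]Cl)c(Br)cc2OC(C)(C)Oc12 | intermediate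
20 | methyl 6-bromo-5-(dimethylsilyl)-2,2-dimethyl-1,3-benzodioxole-4-carboxylate | COC(=O)c1c([SiH](C)C)c(Br)cc2OC(C)(C)Oc12 | intermediate
21 | methyl 6-bromo-5-[bromo(dimethyl)silyl]-2,2-dimethyl-1,3-benzodioxole-4-carboxylate (formed in the flask) | COC(=O)c1c([Si](C)(C)Br)c(Br)cc2OC(C)(C)Oc12 | intermediate
22 | tethered aryne precursor: silyl ether of dienol 15 with the aryl(dimethyl)silyl unit of 20 (Br at future C4a, H at future C8a) | C[C@H](CO[Si](c1ccccc1)(c1ccccc1)C(C)(C)C)CCC[C@H](CO[Si](C)(C)c1c(Br)cc2OC(C)(C)Oc2c1C(=O)OC)/C=C/C=C\C | intermediate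
23 | 7-lithio derivative of 22 (Li between acetal oxygen and bromine; formed in the flask) | C[C@H](CO[Si](c1ccccc1)(c1ccccc1)C(C)(C)C)CCC[C@H](CO[Si](C)(C)c1c(Br)c([Li])c2OC(C)(C)Oc2c1C(=O)OC)/C=C/C=C\C | intermediate
24 | aryne C4a≡C8a derived from 23 (formed in the flask) | C[C@H](CO[Si](c1ccccc1)(c1ccccc1)C(C)(C)C)CCC[C@H](CO[Si](C)(C)C1=C(C(=O)OC)C2=C(C#C1)OC(C)(C)O2)/C=C/C=C\C | intermediate
25 | cycloadduct: acetonide-protected methyl ester of the 1,4-dihydronaphthalene (C2=C3) with (1R)-methyl, (4S)-C4 bridged to C5 through C2′–C1′–O–SiMe2 (seven-membered oxasilepine ring), C7′–OTBDPS | C[C@H](CO[Si](c1ccccc1)(c1ccccc1)C(C)(C)C)CCC[C@@H]2CO[Si](C)(C)c3c(C(=O)OC)c4OC(C)(C)Oc4c5c3[C@H]2C=C[C@H]5C | intermediate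
26 | tetralin siloxane: 25 with C2–C3 saturated | C[C@H](CO[Si](c1ccccc1)(c1ccccc1)C(C)(C)C)CCC[C@@H]2CO[Si](C)(C)c3c(C(=O)OC)c4OC(C)(C)Oc4c5c3[C@H]2CC[C@H]5C | intermediate
27 | methyl ester of 28 (C5–H, both side-chain hydroxyls free; formed in the flask) | C[C@H](CO)CCC[C@H](CO)[C@@H]1CC[C@@H](C)c2c1cc(C(=O)OC)c1OC(C)(C)Oc12 | intermediate
28 | 7,8-O-isopropylidene derivative of the target acid | C[C@H](CO)CCC[C@H](CO)[C@@H]1CC[C@@H](C)c2c1cc(C(=O)O)c1OC(C)(C)Oc12 | intermediate
29 | (5R,8S)-8-[(2S,6S)-1,7-dihydroxy-6-methylheptan-2-yl]-3,4-dihydroxy-5-methyl-5,6,7,8-tetrahydronaphthalene-2-carboxylic acid | C[C@H](CO)CCC[C@H](CO)[C@@H]1CC[C@@H](C)c2c1cc(C(=O)O)c(O)c2O | target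

**Totals**
Total step count: 19. Longest linear sequence: 16 steps (steps 1–11 and 15–19).

**Steps most likely to fail**

Step 16 (key step). What may go wrong: capture of the aryne by ene or [2+2] pathways at the (Z)-propenyl terminus, addition of the amine to the aryne, or insufficient facial discrimination by C2′. Fallback (known reactions, stepwise annulation on the same tether), setting out from 13 and 20 and returning at 28:
- The TES ether of 13 is cleaved (AcOH/THF/H2O) to give hydroxy enal F1.
- F1 is silylated with bromosilane 21 (made from 20 as in step 15) to give bromoaryl silyl ether F2.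
- An intramolecular reductive Heck conjugate arylation (Pd(OAc)2, PPh3, HCO2Na, DMF, 80 °C) closes the seven-membered ring and forms C4a–C4, giving aldehyde F3; C4 is again controlled by C2′ within the ring.
- Wittig ethylidenation (EtPPh3Br, KHMDS) gives (Z)-alkene F4.
- Acid-promoted Friedel–Crafts hydroarylation (TfOH cat., HFIP, 0 °C) closes C8a–C1 through the secondary C1 cation, with the methyl group expected trans to the side chain. The acid also cleaves the aryl–silicon bond, so desilylated tetralin F5 should result after aqueous work-up.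
- F5 is taken through the conditions of step 18 and rejoins the route at 28.

Step 14. What may go wrong: metalation at the wrong ring position (between acetal oxygen and bromine) or collapse of the ortho-bromo arylmagnesium before silylation. Fallback (directed C–H iodination, then halogen–magnesium exchange), setting out from 18 and returning at 20:
- Saponification (LiOH) gives bromo acid F6.
- Carboxylate-directed ortho-iodination (Pd(OAc)2 cat., PhI(OAc)2, I2, DMF) at the only free ortho position gives bromo-iodo acid F7.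
- Esterification (MeI, K2CO3) gives bromo-iodo ester F8.
- Selective iodine–magnesium exchange (iPrMgCl·LiCl, THF, −40 °C) and quenching with ClSiMe2H should give 20.

Step 10. What may go wrong: γ-deprotonation of enal 13 by the basic ylide with erosion of the C2′ stereocentre, or leakage of alkene geometry. Fallback (cross-coupling instead of carbonyl olefination), setting out from 12 and returning at 14:
- Takai olefination of 12 (CrCl2, CHI3, THF) gives (E)-vinyl iodide F9.
- Suzuki–Miyaura coupling with (Z)-prop-1-enylboronic acid (Pd(PPh3)4, aq. KOH, THF), with retention at both partners, gives 14.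

**Further compounds**
F1 | step 16 | (2E,4S,8S)-9-(tert-butyldiphenylsilyloxy)-4-(hydroxymethyl)-8-methylnon-2-enal | C[C@H](CO[Si](c1ccccc1)(c1ccccc1)C(C)(C)C)CCC[C@H](CO)/C=C/C=O
F2 | step 16 | silyl ether of F1 with the aryl(dimethyl)silyl unit of 21 | C[C@H](CO[Si](c1ccccc1)(c1ccccc1)C(C)(C)C)CCC[C@H](CO[Si](C)(C)c1c(Br)cc2OC(C)(C)Oc2c1C(=O)OC)/C=C/C=O
F3 | step 16 | oxasilepine-fused aldehyde (C4a–C4 formed; C3H2–CHO on C4; C8a–H) | C[C@H](CO[Si](c1ccccc1)(c1ccccc1)C(C)(C)C)CCC[C@@H]2CO[Si](C)(C)c3c(C(=O)OC)c4OC(C)(C)Oc4cc3[C@H]2CC=O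
F4 | step 16 | (Z)-but-2-enyl analogue of F3 | C[C@H](CO[Si](c1ccccc1)(c1ccccc1)C(C)(C)C)CCC[C@@H]2CO[Si](C)(C)c3c(C(=O)OC)c4OC(C)(C)Oc4cc3[C@H]2C/C=C\C
F5 | step 16 | desilylated tetralin methyl ester (C5–H, C1′–OH free, C7′–OTBDPS, acetonide) | C[C@H](CO[Si](c1ccccc1)(c1ccccc1)C(C)(C)C)CCC[C@H](CO)[C@@H]1CC[C@@H](C)c2c1cc(C(=O)OC)c1OC(C)(C)Oc12
F6 | step 14 | 6-bromo-2,2-dimethyl-1,3-benzodioxole-4-carboxylic acid | OC(=O)c1cc(Br)cc2OC(C)(C)Oc12
F7 | step 14 | 6-bromo-5-iodo-2,2-dimethyl-1,3-benzodioxole-4-carboxylic acid | OC(=O)c1c(I)c(Br)cc2OC(C)(C)Oc12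
F8 | step 14 | methyl 6-bromo-5-iodo-2,2-dimethyl-1,3-benzodioxole-4-carboxylate | COC(=O)c1c(I)c(Br)cc2OC(C)(C)Oc12
F9 | step 10 | (E)-vinyl iodide from 12 (iodoalkene in place of the formyl group) | C[C@H](CO[Si](c1ccccc1)(c1ccccc1)C(C)(C)C)CCC[C@H](CO[Si](CC)(CC)CC)/C=C/I
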